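## Retrosynthetic overview

1. Last cut: the amide bond of target 26, giving amine 22 and (E)-dodec-2-enoic acid 23.
2. Feature: in the bicyclo[3.3.1]nonane core (ring A = C1, C8, C7, C6, C5, C9; ring B = C1, C2, C3, C4, C5, C9; oxirane C2–C3, OMe on C4, OH on C6, N on C7) the bridgehead carbinol C1 and the bridge ketone C9 form an α-ketol. Returning C8 from C1 to C9 contracts ring A to a cyclopentane (C5, C6, C7, C8, C9) cis-fused to ring B, so bridged ketol 21 comes from hydrindanone ketol 20 by a 1,2-acyloin shift.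
3. 20 comes from hydrindanol 16 (oxirane from C3–O onto C2–OTs, then oxidation at C1); 16 from iodo ketone 15 by samarium Barbier closure C8–C9; 15 from ring B ketone 8 and N-Boc-N,O-isopropylidene-L-serinal 9 by a C5–C6 aldol.
4. 8 comes from methyl 4,6-O-benzylidene-α-D-glucopyranoside 1 by Ferrier carbocyclization (C4–C5). Ring order: ring B, cyclopentane, oxirane, ring A (by one-carbon expansion of the cyclopentane).
5. Locants C1–C9 are kept for all carbocyclic intermediates; β is the face of ring B that carries the C4 methoxy group (seen from it, C1→C2→C3→C4→C5→C9 runs clockwise), α the opposite face.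

Key step: step 16

Remark: 1, 9 (made from L-serine) and 23 are taken as commercial; in step 6 the carbocyclization is assumed to give mainly the 4β-hydroxy epimer, as is usual for gluco-configured enopyranosides.

## Route

Step 1
Reactants: 1 methyl 4,6-O-benzylidene-α-D-glucopyranoside
Product: 2 methyl 2-O-benzoyl-4,6-O-benzylidene-α-D-glucopyranoside
Conditions: 1-benzoylimidazole (1.1 equiv), CHCl3, reflux
Reagents that add atoms: 1-benzoylimidazole, O=C(c1ccccc1)n1ccnc1
Why: Regioselective acyl transfer: O2, next to the anomeric carbon, is the more reactive hydroxyl of the 2,3-diol in α-glucosides, so the 2-benzoate should be the main product; no stereocenter is touched.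

Step 2
Reactants: 2 methyl 2-O-benzoyl-4,6-O-benzylidene-α-D-glucopyranoside
Product: 3 methyl 2-O-benzoyl-4,6-O-benzylidene-3-O-tosyl-α-D-glucopyranoside
Conditions: TsCl (3 equiv), pyridine, DMAP (cat.), 50 °C
Reagents that add atoms: 4-methylbenzenesulfonyl chloride, Cc1ccc(S(=O)(=O)Cl)cc1
Why: Sulfonylation of the one free hydroxyl (O–S bond formation, retention at C3) installs the later leaving group at core C2 as a tosylate, which has no acidic α-protons for the amide base of step 8.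

Step 3
Reactants: 3 methyl 2-O-benzoyl-4,6-O-benzylidene-3-O-tosyl-α-D-glucopyranoside
Product: 4 methyl 2-O-benzoyl-4-O-benzyl-3-O-tosyl-α-D-glucopyranoside
Conditions: BH3·THF (5 equiv), Cu(OTf)2 (5 mol %), CH2Cl2, rt
Reagents that add atoms: none
Why: Lewis-acid-catalysed regioselective reductive opening of the 4,6-O-benzylidene acetal with borane should leave the benzyl group on O4 and free the primary O6; ester and sulfonate are tolerated and no stereocenter is touched.

Step 4
Reactants: 4 methyl 2-O-benzoyl-4-O-benzyl-3-O-tosyl-α-D-glucopyranoside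
Product: 5 methyl 2-O-benzoyl-4-O-benzyl-6-deoxy-6-iodo-3-O-tosyl-α-D-glucopyranoside
Conditions: I2, PPh3, imidazole, toluene, 70 °C
Reagents that add atoms: iodine, II
Why: Appel-type iodination of the primary alcohol (SN2 on the alkoxyphosphonium ion); the hindered secondary tosylate should not be displaced.

Step 5
Reactants: 5 methyl 2-O-benzoyl-4-O-benzyl-6-deoxy-6-iodo-3-O-tosyl-α-D-glucopyranoside
Product: 6 methyl 2-O-benzoyl-4-O-benzyl-6-deoxy-3-O-tosyl-α-D-xylo-hex-5-enopyranoside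
Conditions: AgF, pyridine, rt, dark
Reagents that add atoms: none
Why: Silver-assisted dehydroiodination (E2) gives the exocyclic enol ether under conditions mild enough for the benzoate and the tosylate.

Step 6
Reactants: 6 methyl 2-O-benzoyl-4-O-benzyl-6-deoxy-3-O-tosyl-α-D-xylo-hex-5-enopyranoside
Product: 7 3β-benzoyloxy-1β-benzyloxy-4β-hydroxy-2α-(tosyloxy)cyclohexan-9-one (ring B; C5 is CH2)
Conditions: Hg(OCOCF3)2 (5 mol %), acetone–H2O (2:1), rt
Reagents that add atoms: water, O
Why: Ferrier carbocyclization (hydroxymercuration of the enol ether, loss of methanol, then 6-exo aldol of the α-mercurio ketone onto the unmasked aldehyde) forms C4–C5 and ring B; the new C4 hydroxyl is expected axial and trans to the C2 substituent, that is β, as is the rule for gluco-configured substrates.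

Step 7
Reactants: 7 3β-benzoyloxy-1β-benzyloxy-4β-hydroxy-2α-(tosyloxy)cyclohexan-9-one
Product: 8 3β-benzoyloxy-1β-benzyloxy-4β-methoxy-2α-(tosyloxy)cyclohexan-9-one
Conditions: MeOTf, 2,6-di-tert-butyl-4-methylpyridine, CH2Cl2, 0 °C → rt
Reagents that add atoms: methyl trifluoromethanesulfonate, COS(=O)(=O)C(F)(F)F
Why: O-Methylation with a hard electrophile and a non-nucleophilic hindered base avoids β-elimination of the β-hydroxy ketone and migration of the neighbouring benzoate; configuration at C4 is retained.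

Step 8
Reactants: 8 3β-benzoyloxy-1β-benzyloxy-4β-methoxy-2α-(tosyloxy)cyclohexan-9-one; 9 N-Boc-N,O-isopropylidene-L-serinal [(S)-tert-butyl 4-formyl-2,2-dimethyloxazolidine-3-carboxylate]
Product: 12 aldol adduct: ketone 8 carrying on C5 (α-face) the (6R)-hydroxy[(4S)-3-Boc-2,2-dimethyloxazolidin-4-yl]methyl group (C7 = oxazolidine C4; C8 = oxazolidine C5), via lithium enolate 10 (not isolated), via titanium enolate 11 (not isolated)
Conditions: LiN(iPr)2 (1.1 equiv), THF, −78 °C; ClTi(OiPr)3, −78 → −40 °C; 9, −78 °C; aq. NH4Cl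
Reagents that add atoms: none
Why: Directed aldol addition of a triisopropoxytitanium enolate: kinetic deprotonation takes the C5 methylene rather than the C1 methine; the aldehyde should enter C5 axially and anti to the axial C4 methoxy group (C6 on the α-face), on the Felkin–Anh (non-chelation) face of the α-amino aldehyde (6R, anti to N), and through the syn-selective pathway usual for titanium alkoxide enolates of cyclic ketones, so all three elements point to the same isomer.

Step 9
Reactants: 12 aldol adduct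
Product: 13 C6 tert-butyldimethylsilyl ether of 12
Conditions: TBSOTf, 2,6-lutidine, CH2Cl2, −78 → −20 °C
Reagents that add atoms: tert-butyldimethylsilyl trifluoromethanesulfonate, CC(C)(C)[Si](C)(C)OS(=O)(=O)C(F)(F)F
Why: Silylation of the β-hydroxy ketone at low temperature blocks retro-aldol cleavage and later distinguishes O6 from O1; no stereocenter is touched.

Step 10
Reactants: 13 C6 tert-butyldimethylsilyl ether of 12
Product: 14 ketone 8 carrying on C5 (α-face) the (6R,7S)-CH(OTBS)–CH(NHBoc)–CH2OH chain (C6, C7, C8)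
Conditions: p-TsOH·H2O (0.1 equiv), MeOH, 0 °C → rt
Reagents that add atoms: none
Why: Acid-catalysed methanolysis of the N,O-isopropylidene acetal frees the C8 hydroxyl and the carbamate N–H, while the secondary silyl ether, the Boc group, the esters and the ketone should survive these mild conditions.

Step 11
Reactants: 14 N-Boc amino alcohol
Product: 15 iodo ketone: ketone 8 carrying on C5 (α-face) the (6R,7R)-CH(OTBS)–CH(NHBoc)–CH2I chain
Conditions: I2, PPh3, imidazole, CH2Cl2, 0 °C → rt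
Reagents that add atoms: iodine, II
Why: Appel-type iodination of the primary alcohol (SN2) gives the C8 iodide; C7 is not touched (its descriptor changes only because iodine outranks oxygen).

Step 12
Reactants: 15 iodo ketone
Product: 16 (6R,7S,9R)-3β-benzoyloxy-1β-benzyloxy-7-(Boc-amino)-6-(TBS-oxy)-9β-hydroxy-4β-methoxy-2α-(tosyloxy)-cis-hydrindane (5β-H)
Conditions: SmI2 (3 equiv), HMPA, THF, −78 → 0 °C; aq. NH4Cl
Reagents that add atoms: none
Why: Intramolecular samarium Barbier reaction: the primary iodide is reduced to an alkylsamarium that adds to the C9 ketone in a 5-exo closure (C8–C9); a five-membered ring can only be cis-fused here, so C8 enters on the α-face where C6 already stands and the new tertiary hydroxyl is β (9R).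

Step 13
Reactants: 16 cis-hydrindanol
Product: 18 (6R,7S,9R)-1β-benzyloxy-7-(Boc-amino)-6-(TBS-oxy)-2β,3β-epoxy-9β-hydroxy-4β-methoxy-cis-hydrindane, via hydroxy tosylate 17 (not isolated)
Conditions: K2CO3 (2 equiv), MeOH, rt
Reagents that add atoms: none
Why: Methanolysis of the benzoate frees the C3 alkoxide, which after ring flip stands anti to the C2 tosylate and displaces it (intramolecular Williamson SN2) with inversion at C2, so the oxirane oxygen lies β, cis to the C4 methoxy group; the benzylated C1 oxygen cannot compete.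

Step 14
Reactants: 18 benzyloxy epoxide
Product: 19 (6R,7S,9R)-7-(Boc-amino)-6-(TBS-oxy)-2β,3β-epoxy-1β,9β-dihydroxy-4β-methoxy-cis-hydrindane
Conditions: H2 (1 atm), Pd(OH)2/C, EtOAc, rt
Reagents that add atoms: none
Why: Hydrogenolysis of the benzyl ether; the non-benzylic oxirane, the silyl ether and the carbamate should be inert, and no stereocenter is touched.

Step 15
Reactants: 19 epoxy diol
Product: 20 (2S,3S,4S,5R,6R,7S,9R)-7-(Boc-amino)-6-(TBS-oxy)-2,3-epoxy-9-hydroxy-4-methoxy-cis-hydrindan-1-one (ketol precursor)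
Conditions: Dess–Martin periodinane, CH2Cl2, 0 °C → rt
Reagents that add atoms: none
Why: Dess–Martin oxidation of the only secondary alcohol gives the C1 ketone; the tertiary C9 hydroxyl cannot be oxidised and the oxirane carbon C2 does not enolise.

Step 16
Reactants: 20 ketol precursor
Product: 21 (1S,2S,3S,4S,5R,6R,7S)-7-(Boc-amino)-6-(TBS-oxy)-2,3-epoxy-1-hydroxy-4-methoxybicyclo[3.3.1]nonan-9-one
Conditions: Al(OtBu)3 (2 equiv), toluene, 60 °C; aq. Rochelle salt
Reagents that add atoms: none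
Why: The C9 aluminium alkoxide chelates the C1 carbonyl; as the C9–O bond becomes the new carbonyl, the C9–C8 σ bond shifts suprafacially to C1, whose oxygen is left as the alkoxide (C1–C8 formed, C8–C9 broken). This is an α-ketol (acyloin) rearrangement, closest to the aluminium-alkoxide D-homoannulation of 17-hydroxy-20-keto steroids. Ring A (C1, C8, C7, C6, C5, C9) is closed by this 1,2-alkyl shift, a one-carbon expansion of the cyclopentane and not an end-to-end cyclization, and C9 becomes the one-carbon bridge. The one new stereocenter, C1, is fixed by the cis ring fusion: C8 sits on the α-face with C6 and migrates with retention on that face, so the hydroxyl is left β (1S), the only arrangement in which ring A can span C1 and C5. The step needs C8 and not C5 to migrate: in the five-membered chelate the C9 oxygen lies near the C1 carbonyl plane (equatorial on ring B), which sets C8 axial and close to parallel with the carbonyl π* orbital, whereas the C9–C5 ring bond is less well aligned and its shift would give a more strained oxirane-fused cyclopentane. The shift is reversible and is expected to drain to 21, which sheds the cyclopentane and hydrindane strain and trades the inductively destabilised oxirane-flanked carbonyl for a plain bridge ketone.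

Step 17
Reactants: 21 bridged ketol
Product: 22 (1S,2S,3S,4S,5R,6R,7S)-7-amino-6-(TBS-oxy)-2,3-epoxy-1-hydroxy-4-methoxybicyclo[3.3.1]nonan-9-one
Conditions: TFA/CH2Cl2 (1:4), 0 °C; aq. NaHCO3
Reagents that add atoms: none
Why: Acidolysis of the tert-butyl carbamate; the oxirane is flanked by electron-poor carbons and the secondary silyl ether is slow to cleave under these conditions, and no stereocenter is touched.

Step 18
Reactants: 22 amine; 23 (E)-dodec-2-enoic acid
Product: 25 (E)-N-[(1S,2S,3S,4S,5R,6R,7S)-6-(TBS-oxy)-2,3-epoxy-1-hydroxy-4-methoxy-9-oxobicyclo[3.3.1]nonan-7-yl]dodec-2-enamide, via benzotriazolyl ester 24 (not isolated)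
Conditions: DIC, HOBt, CH2Cl2, 0 °C → rt
Reagents that add atoms: none
Why: Carbodiimide amide coupling through the benzotriazolyl ester; the primary amine should be acylated far faster than the hindered bridgehead hydroxyl, and the E-alkene is not touched.

Step 19
Reactants: 25 silyl-protected amide
Product: 26 (E)-N-[(1S,2S,3S,4S,5S,6R,7S)-2,3-epoxy-1,6-dihydroxy-4-methoxy-9-oxobicyclo[3.3.1]nonan-7-yl]dodec-2-enamide (target)
Conditions: HF·pyridine, pyridine/THF, 0 °C → rt
Reagents that add atoms: none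
Why: Fluoride desilylation under buffered, non-basic conditions frees the C6 hydroxyl without retro-aldol cleavage of the resulting β-hydroxy ketone (C6–OH/C9=O); the C5 descriptor changes only through CIP priorities.

## Compound list

1 | methyl 4,6-O-benzylidene-α-D-glucopyranoside (acetal carbon R) | CO[C@H]1O[C@@H]2CO[C@@H](c3ccccc3)O[C@H]2[C@H](O)[C@H]1O | starting material
2 | methyl 2-O-benzoyl-4,6-O-benzylidene-α-D-glucopyranoside | CO[C@H]1O[C@@H]2CO[C@@H](c3ccccc3)O[C@H]2[C@H](O)[C@H]1OC(=O)c1ccccc1 | intermediate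
3 | methyl 2-O-benzoyl-4,6-O-benzylidene-3-O-tosyl-α-D-glucopyranoside | CO[C@H]1O[C@@H]2CO[C@@H](c3ccccc3)O[C@H]2[C@H](OS(=O)(=O)c2ccc(C)cc2)[C@H]1OC(=O)c1ccccc1 | intermediate
4 | methyl 2-O-benzoyl-4-O-benzyl-3-O-tosyl-α-D-glucopyranoside | CO[C@H]1O[C@H](CO)[C@@H](OCc2ccccc2)[C@H](OS(=O)(=O)c2ccc(C)cc2)[C@H]1OC(=O)c1ccccc1 | intermediate
5 | methyl 2-O-benzoyl-4-O-benzyl-6-deoxy-6-iodo-3-O-tosyl-α-D-glucopyranoside | CO[C@H]1O[C@H](CI)[C@@H](OCc2ccccc2)[C@H](OS(=O)(=O)c2ccc(C)cc2)[C@H]1OC(=O)c1ccccc1 | intermediate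
6 | methyl 2-O-benzoyl-4-O-benzyl-6-deoxy-3-O-tosyl-α-D-xylo-hex-5-enopyranoside | CO[C@H]1OC(=C)[C@@H](OCc2ccccc2)[C@H](OS(=O)(=O)c2ccc(C)cc2)[C@H]1OC(=O)c1ccccc1 | intermediate
7 | 3β-benzoyloxy-1β-benzyloxy-4β-hydroxy-2α-(tosyloxy)cyclohexan-9-one | O=C1C[C@H](O)[C@H](OC(=O)c2ccccc2)[C@@H](OS(=O)(=O)c2ccc(C)cc2)[C@@H]1OCc1ccccc1 | intermediate
8 | 3β-benzoyloxy-1β-benzyloxy-4β-methoxy-2α-(tosyloxy)cyclohexan-9-one (ring B ketone) | O=C1C[C@H](OC)[C@H](OC(=O)c2ccccc2)[C@@H](OS(=O)(=O)c2ccc(C)cc2)[C@@H]1OCc1ccccc1 | intermediate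
9 | N-Boc-N,O-isopropylidene-L-serinal, (S)-tert-butyl 4-formyl-2,2-dimethyloxazolidine-3-carboxylate | CC(C)(C)OC(=O)N1[C@@H](COC1(C)C)C=O | starting material
10 | lithium C9,C5-enolate of 8 | [Li]OC1=C[C@H](OC)[C@H](OC(=O)c2ccccc2)[C@@H](OS(=O)(=O)c2ccc(C)cc2)[C@@H]1OCc1ccccc1 | intermediate (not isolated)
11 | triisopropoxytitanium C9,C5-enolate of 8 | CC(C)O[Ti](OC(C)C)(OC(C)C)OC1=C[C@H](OC)[C@H](OC(=O)c2ccccc2)[C@@H](OS(=O)(=O)c2ccc(C)cc2)[C@@H]1OCc1ccccc1 | intermediate (not isolated)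
12 | aldol adduct, 5α-[(6R)-hydroxy((4S)-3-Boc-2,2-dimethyloxazolidin-4-yl)methyl] derivative of 8 | O=C1[C@@H]([C@@H](O)[C@@H]2COC(C)(C)N2C(=O)OC(C)(C)C)[C@H](OC)[C@H](OC(=O)c2ccccc2)[C@@H](OS(=O)(=O)c2ccc(C)cc2)[C@@H]1OCc1ccccc1 | intermediate
13 | C6 tert-butyldimethylsilyl ether of 12 | O=C1[C@@H]([C@@H](O[Si](C)(C)C(C)(C)C)[C@@H]2COC(C)(C)N2C(=O)OC(C)(C)C)[C@H](OC)[C@H](OC(=O)c2ccccc2)[C@@H](OS(=O)(=O)c2ccc(C)cc2)[C@@H]1OCc1ccccc1 | intermediate
14 | (6R,7S) N-Boc amino alcohol (C8–OH) | O=C1[C@@H]([C@@H](O[Si](C)(C)C(C)(C)C)[C@H](CO)NC(=O)OC(C)(C)C)[C@H](OC)[C@H](OC(=O)c2ccccc2)[C@@H](OS(=O)(=O)c2ccc(C)cc2)[C@@H]1OCc1ccccc1 | intermediate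
15 | (6R,7R) iodo ketone (C8–I) | O=C1[C@@H]([C@@H](O[Si](C)(C)C(C)(C)C)[C@H](CI)NC(=O)OC(C)(C)C)[C@H](OC)[C@H](OC(=O)c2ccccc2)[C@@H](OS(=O)(=O)c2ccc(C)cc2)[C@@H]1OCc1ccccc1 | intermediate
16 | (6R,7S,9R)-3β-benzoyloxy-1β-benzyloxy-7-(Boc-amino)-6-(TBS-oxy)-9β-hydroxy-4β-methoxy-2α-(tosyloxy)-cis-hydrindane | CC(C)(C)OC(=O)N[C@H]1C[C@]2(O)[C@@H](OCc3ccccc3)[C@H](OS(=O)(=O)c3ccc(C)cc3)[C@@H](OC(=O)c3ccccc3)[C@@H](OC)[C@@H]2[C@H]1O[Si](C)(C)C(C)(C)C | intermediate
17 | 3β-hydroxy-2α-tosyloxy hydrindane (debenzoylated 16) | CC(C)(C)OC(=O)N[C@H]1C[C@]2(O)[C@@H](OCc3ccccc3)[C@H](OS(=O)(=O)c3ccc(C)cc3)[C@@H](O)[C@@H](OC)[C@@H]2[C@H]1O[Si](C)(C)C(C)(C)C | intermediate (not isolated)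
18 | (6R,7S,9R)-1β-benzyloxy-2β,3β-epoxy hydrindanol | CC(C)(C)OC(=O)N[C@H]1C[C@]2(O)[C@@H](OCc3ccccc3)[C@H]3O[C@H]3[C@@H](OC)[C@@H]2[C@H]1O[Si](C)(C)C(C)(C)C | intermediate
19 | (6R,7S,9R)-2β,3β-epoxy-1β,9β-dihydroxy hydrindane | CC(C)(C)OC(=O)N[C@H]1C[C@]2(O)[C@@H](O)[C@H]3O[C@H]3[C@@H](OC)[C@@H]2[C@H]1O[Si](C)(C)C(C)(C)C | intermediate
20 | (2S,3S,4S,5R,6R,7S,9R)-7-(Boc-amino)-6-(TBS-oxy)-2,3-epoxy-9-hydroxy-4-methoxy-cis-hydrindan-1-one (key-step precursor) | CC(C)(C)OC(=O)N[C@H]1C[C@]2(O)C(=O)[C@H]3O[C@H]3[C@@H](OC)[C@@H]2[C@H]1O[Si](C)(C)C(C)(C)C | intermediate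
21 | (1S,2S,3S,4S,5R,6R,7S)-7-(Boc-amino)-6-(TBS-oxy)-2,3-epoxy-1-hydroxy-4-methoxybicyclo[3.3.1]nonan-9-one (key-step product) | CC(C)(C)OC(=O)N[C@H]1C[C@@]2(O)C(=O)[C@@H]([C@H]1O[Si](C)(C)C(C)(C)C)[C@H](OC)[C@@H]1O[C@@H]12 | intermediate
22 | 7-amino-6-(TBS-oxy) bridged ketol | N[C@H]1C[C@@]2(O)C(=O)[C@@H]([C@H]1O[Si](C)(C)C(C)(C)C)[C@H](OC)[C@@H]1O[C@@H]12 | intermediate
23 | (E)-dodec-2-enoic acid | CCCCCCCCC/C=C/C(=O)O | starting material
24 | benzotriazol-1-yl (E)-dodec-2-enoate | CCCCCCCCC/C=C/C(=O)On1nnc2ccccc21 | intermediate (not isolated)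
25 | 6-O-TBS ether of the target amide | CCCCCCCCC/C=C/C(=O)N[C@H]1C[C@@]2(O)C(=O)[C@@H]([C@H]1O[Si](C)(C)C(C)(C)C)[C@H](OC)[C@@H]1O[C@@H]12 | intermediate
26 | (E)-N-[(1S,2S,3S,4S,5S,6R,7S)-2,3-epoxy-1,6-dihydroxy-4-methoxy-9-oxobicyclo[3.3.1]nonan-7-yl]dodec-2-enamide | CCCCCCCCC/C=C/C(=O)N[C@H]1C[C@@]2(O)C(=O)[C@@H]([C@H]1O)[C@H](OC)[C@@H]1O[C@@H]12 | target

## Step count and risks

Total step count: 19. Longest linear sequence: 19 steps (1 → 26); 9 and 23 enter as commercial materials.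

Steps most likely to fail:

1. Step 16 (ketol shift). The ketol equilibrium may rest on the side of the fused isomer, the C9–C5 ring bond may shift in competition, or the aluminium alkoxide may open the oxirane. The fallback sets out from 16 and comes back at 21; it runs the shift before the oxirane exists, on a more electrophilic α-sulfonyloxy ketone. Hydrogenolysis of 16 (H2, Pd(OH)2/C) gives the C1 alcohol F1, and Dess–Martin oxidation gives the α-tosyloxy ketol F2. With no oxirane present, F2 can be treated with Al(OtBu)3 or with the stronger BF3·OEt2 to give the bridged tosyloxy ketol F3. K2CO3 in MeOH then removes the benzoate (hydroxy tosylate F4, not isolated) and closes the oxirane by displacement of the C2 tosylate, which gives 21.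

2. Step 8 (aldol). The C5 enolate may lose methanol by β-elimination, or the addition may go through a closed transition state and deliver the C6-epimeric (anti) aldol. The fallback sets out from 8 and comes back at 12. Ketone 8 is deprotonated with LiN(iPr)2 in the presence of TMSCl (in situ quench, THF, −78 °C), so that the enolate is trapped at once as the trimethylsilyl enol ether F5. F5 is isolated and added to 9 in a Mukaiyama aldol reaction (BF3·OEt2, CH2Cl2, −78 °C), an open-transition-state addition under Felkin–Anh control with no free basic enolate; aqueous work-up returns 12.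

3. Step 12 (Barbier closure). Electron transfer to the α-benzyloxy ketone with loss of the C1 benzyloxy group, or β-elimination of the carbamate from the alkylsamarium, may outrun ring closure. The fallback sets out from 14 and comes back at 16. Dess–Martin oxidation of 14 gives the aldehyde F6, which is used at once. SmI2 in THF then effects an intramolecular ketone–aldehyde pinacol coupling, in which the aldehyde is reduced first, and gives the cis-fused cis-diol F7. The secondary C8 hydroxyl is converted selectively with PhOC(S)Cl and pyridine into the phenyl thionocarbonate F8, and Barton–McCombie deoxygenation (Bu3SnH, AIBN, toluene, 80 °C) gives 16.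

Further compounds
F1 | step 16 | C1 alcohol from hydrogenolysis of 16 (1β-OH, 2α-OTs, 3β-OBz) | CC(C)(C)OC(=O)N[C@H]1C[C@]2(O)[C@@H](O)[C@H](OS(=O)(=O)c3ccc(C)cc3)[C@@H](OC(=O)c3ccccc3)[C@@H](OC)[C@@H]2[C@H]1O[Si](C)(C)C(C)(C)C
F2 | step 16 | 3β-benzoyloxy-2α-tosyloxy-9β-hydroxy-cis-hydrindan-1-one (α-tosyloxy ketol) | CC(C)(C)OC(=O)N[C@H]1C[C@]2(O)C(=O)[C@H](OS(=O)(=O)c3ccc(C)cc3)[C@@H](OC(=O)c3ccccc3)[C@@H](OC)[C@@H]2[C@H]1O[Si](C)(C)C(C)(C)C
F3 | step 16 | 3β-benzoyloxy-2α-tosyloxy-1-hydroxybicyclo[3.3.1]nonan-9-one (bridged tosyloxy ketol) | CC(C)(C)OC(=O)N[C@H]1C[C@@]2(O)C(=O)[C@@H]([C@H]1O[Si](C)(C)C(C)(C)C)[C@H](OC)[C@H](OC(=O)c1ccccc1)[C@H]2OS(=O)(=O)c1ccc(C)cc1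
F4 | step 16 | 3β-hydroxy-2α-tosyloxy bridged ketol (debenzoylated F3) | CC(C)(C)OC(=O)N[C@H]1C[C@@]2(O)C(=O)[C@@H]([C@H]1O[Si](C)(C)C(C)(C)C)[C@H](OC)[C@H](O)[C@H]2OS(=O)(=O)c1ccc(C)cc1
F5 | step 8 | trimethylsilyl C9,C5-enol ether of 8 | C[Si](C)(C)OC1=C[C@H](OC)[C@H](OC(=O)c2ccccc2)[C@@H](OS(=O)(=O)c2ccc(C)cc2)[C@@H]1OCc1ccccc1
F6 | step 12 | C8 aldehyde from 14 | O=C1[C@@H]([C@@H](O[Si](C)(C)C(C)(C)C)[C@H](C=O)NC(=O)OC(C)(C)C)[C@H](OC)[C@H](OC(=O)c2ccccc2)[C@@H](OS(=O)(=O)c2ccc(C)cc2)[C@@H]1OCc1ccccc1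
F7 | step 12 | 8,9-cis-diol (C8 hydroxyl cis to the C9 hydroxyl) of hydrindane 16 | CC(C)(C)OC(=O)N[C@H]1[C@@H](O)[C@]2(O)[C@@H](OCc3ccccc3)[C@H](OS(=O)(=O)c3ccc(C)cc3)[C@@H](OC(=O)c3ccccc3)[C@@H](OC)[C@@H]2[C@H]1O[Si](C)(C)C(C)(C)C
F8 | step 12 | C8 O-phenyl thionocarbonate of F7 | CC(C)(C)OC(=O)N[C@H]1[C@@H](OC(=S)Oc3ccccc3)[C@]2(O)[C@@H](OCc3ccccc3)[C@H](OS(=O)(=O)c3ccc(C)cc3)[C@@H](OC(=O)c3ccccc3)[C@@H](OC)[C@@H]2[C@H]1O[Si](C)(C)C(C)(C)C
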